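**Retrosynthetic overview**

1. Target 19 comes from arylboronate 18 by oxidation of the C–B bond; boron stands in for the ring A hydroxyl.
2. Ring A is the only ring made and is formed last. Its C3(Br)–C4(H)–C5(Br)–C6(H) segment, with both bromines meta to the C1 hydroxyl, is C3–C6 of 3,5-dibromo-2-pyrone 16. C1 and C2, the two oxygen-bearing carbons, are the alkyne carbons of ynol ether boronate 14. A [4+2] cycloaddition followed by loss of CO2 forms bonds C2–C3 and C1–C6.
3. Boronate 14 comes from phenol 7 (rings B and C) by O-vinylation, bromination and double dehydrobromination to the ethynyl ether 11, then borylation of the acetylenic C–H.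
4. Phenol 7 comes from 5-bromo-2-methoxyphenol 4 by dibromination ortho and para to the free OH, O-arylation with iodonium salt 3 (from 2,4-dibromo-1-iodobenzene 1) and O-demethylation. Pyrone 16 comes from coumalic acid 15.

Key step: step 10

Remark: compounds 1, 4 and 15 are taken as commercial. From compound 5 onward no alkyllithium or Grignard reagent is used, because bromine–metal exchange on the polybrominated rings would outrun any other reaction; only amide, alkoxide and amine bases appear.

**Route**

Step 1
Reactants: 1 2,4-dibromo-1-iodobenzene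
Product: 3 (2,4-dibromophenyl)(2,4,6-trimethoxyphenyl)iodonium tosylate, via hydroxy(tosyloxy)iodoarene 2 (not isolated)
Conditions: mCPBA, TsOH·H2O, MeCN, 77 °C; then 1,3,5-trimethoxybenzene, 77 °C; precipitation with Et2O
Reagents that add atoms: p-toluenesulfonic acid Cc1ccc(S(=O)(=O)O)cc1; 1,3,5-trimethoxybenzene COc1cc(OC)cc(OC)c1
Why: One-pot peracid oxidation of the aryl iodide to the hydroxy(tosyloxy)iodoarene and electrophilic substitution on the very electron-rich trimethoxybenzene is the standard entry to aryl(trimethoxyphenyl)iodonium salts of trivalent iodine, and the bromines are inert to the peracid.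

Step 2
Reactants: 4 5-bromo-2-methoxyphenol
Product: 5 2,3,4-tribromo-6-methoxyphenol
Conditions: Br2 (2.1 equiv), NaOAc, AcOH, rt
Reagents that add atoms: bromine BrBr
Why: Electrophilic aromatic bromination is steered by the free hydroxyl into its only open ortho and para positions (C6 and C4 of 4), which flank the bromine already at C5 and give the contiguous tribromide, while the position ortho to the methoxy group is much less activated and should stay free.

Step 3
Reactants: 5 2,3,4-tribromo-6-methoxyphenol; 3 (2,4-dibromophenyl)(2,4,6-trimethoxyphenyl)iodonium tosylate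
Product: 6 1,2,3-tribromo-4-(2,4-dibromophenoxy)-5-methoxybenzene
Conditions: KOtBu, THF, 0 °C; then 3, 40 °C
Reagents that add atoms: none
Why: Metal-free O-arylation of a phenoxide with a diaryliodonium salt (ligand coupling at trivalent iodine) tolerates two ortho substituents on the phenoxide and bromine on both partners, and the electron-poor ortho-bromo aryl group is transferred while the trimethoxyphenyl group leaves as its aryl iodide.

Step 4
Reactants: 6 1,2,3-tribromo-4-(2,4-dibromophenoxy)-5-methoxybenzene
Product: 7 3,4,5-tribromo-2-(2,4-dibromophenoxy)phenol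
Conditions: BBr3, CH2Cl2, −78 °C to rt; then H2O
Reagents that add atoms: none
Why: BBr3 cleaves the methyl aryl ether (Lewis acid demethylation, bromide attack at methyl) and leaves the diaryl ether and all aryl bromides untouched.

Step 5
Reactants: 7 3,4,5-tribromo-2-(2,4-dibromophenoxy)phenol
Product: 8 1,2,3-tribromo-4-(2,4-dibromophenoxy)-5-(ethenyloxy)benzene
Conditions: 2,4,6-trivinylcyclotriboroxane·pyridine, Cu(OAc)2, pyridine, CH2Cl2, O2 (balloon), rt
Reagents that add atoms: 2,4,6-trivinylcyclotriboroxane–pyridine complex C=CB1OB(C=C)OB(C=C)O1.c1ccncc1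
Why: Oxidative O-vinylation of a phenol with a vinylboron reagent mediated by divalent copper acetate (Chan–Lam coupling) runs at room temperature, where the aryl bromides do not enter copper chemistry.

Step 6
Reactants: 8 1,2,3-tribromo-4-(2,4-dibromophenoxy)-5-(ethenyloxy)benzene
Product: 10 1,2,3-tribromo-5-{[(Z)-2-bromoethenyl]oxy}-4-(2,4-dibromophenoxy)benzene, via dibromide 9 (not isolated)
Conditions: Br2 (1.0 equiv), CH2Cl2, −78 °C; then DBU, −78 °C to rt
Reagents that add atoms: bromine BrBr
Why: Bromine adds to the electron-rich enol ether double bond far faster than it substitutes the deactivated bromoarene rings, and amine-induced dehydrobromination (E2) of a 1,2-dibromoethyl ether is the classical way to 2-bromovinyl ethers, expected mainly as the Z isomer, with any E or 1-bromovinyl isomer converging on the same alkyne in step 7.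

Step 7
Reactants: 10 1,2,3-tribromo-5-{[(Z)-2-bromoethenyl]oxy}-4-(2,4-dibromophenoxy)benzene
Product: 11 1,2,3-tribromo-4-(2,4-dibromophenoxy)-5-(ethynyloxy)benzene
Conditions: KOtBu (2.5 equiv), THF, −20 °C to rt; then NH4Cl (aq)
Reagents that add atoms: none
Why: Alkoxide-induced anti E2 dehydrobromination of a 2-bromovinyl aryl ether is the classical synthesis of aryloxyacetylenes, and KOtBu in THF at or below room temperature is too weak to metalate the bromoarene rings.

Step 8
Reactants: 11 1,2,3-tribromo-4-(2,4-dibromophenoxy)-5-(ethynyloxy)benzene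
Product: 14 2-{[3,4,5-tribromo-2-(2,4-dibromophenoxy)phenoxy]ethynyl}-4,4,5,5-tetramethyl-1,3,2-dioxaborolane, via lithium acetylide 12 (not isolated), via lithium alkynylborate 13 (not isolated)
Conditions: LiN(SiMe3)2 (1.05 equiv), THF, −78 °C; i-PrOBpin, −78 °C; HCl in Et2O (1.05 equiv), −78 °C to rt; non-aqueous work-up
Reagents that add atoms: 2-isopropoxy-4,4,5,5-tetramethyl-1,3,2-dioxaborolane CC(C)OB1OC(C)(C)C(C)(C)O1
Why: The acetylenic C–H (pKa about 25) is removed by LiN(SiMe3)2, which neither exchanges with aryl bromides nor deprotonates the arene rings, and the acetylide is trapped by the boron electrophile as a borate that one equivalent of anhydrous HCl collapses to the alkynyl pinacolboronate (deprotonation–borylation of a terminal alkyne).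

Step 9
Reactants: 15 coumalic acid (2-oxo-2H-pyran-5-carboxylic acid)
Product: 16 3,5-dibromo-2H-pyran-2-one
Conditions: NBS (2.5 equiv), LiOAc, MeCN/H2O, rt
Reagents that add atoms: N-bromosuccinimide O=C1CCC(=O)N1Br
Why: Bromodecarboxylation of the carboxylate at C5 (Hunsdiecker-type ipso substitution) together with electrophilic bromination at the nucleophilic C3 of the pyrone gives the 3,5-dibromide in one operation.

Step 10
Reactants: 16 3,5-dibromo-2H-pyran-2-one; 14 2-{[3,4,5-tribromo-2-(2,4-dibromophenoxy)phenoxy]ethynyl}-4,4,5,5-tetramethyl-1,3,2-dioxaborolane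
Product: 18 2-{3,5-dibromo-2-[3,4,5-tribromo-2-(2,4-dibromophenoxy)phenoxy]phenyl}-4,4,5,5-tetramethyl-1,3,2-dioxaborolane, via bicyclic lactone 17 (not isolated)
Conditions: 16 (2 equiv), mesitylene, 150–160 °C, sealed tube, anhydrous
Reagents that add atoms: none
Why: An inverse-electron-demand [4+2] cycloaddition of the electron-poor pyrone 16 (diene C3–C6) with the push–pull alkyne 14 gives the bridged lactone 17, which loses CO2 at once by retro-[4+2], so ring A is closed by cycloaddition (bonds C2–C3 and C1–C6 of ring A) and arrives aromatic without an oxidation step. The closest known reactions are the thermal benzannulation of 2-pyrones with alkynyl pinacolboronates to arylboronates and the Diels–Alder reactions of 3,5-dibromo-2-pyrone with enol ethers; here the same reaction type is applied to a new pair of partners. No stereocentre remains, because the two bridgehead centres of racemic 17 vanish with the CO2. The step needs one orientation: the boron-bearing carbon (beta to oxygen, the nucleophilic end, polarised the same way by the oxygen lone pair and by the empty boron orbital) must bond to pyrone C6, the electrophilic terminus of the dienoate, and the aryloxy carbon to the brominated C3, which is the sense in which enol ethers add to this pyrone and also places the bulky Bpin next to CH instead of CBr. The aryl ynol ether has no C–H beta to oxygen for retro-ene loss of a ketene, the aryl bromides and the C–B bond are inert to heat in the absence of metals, and the excess of 16 is meant to offset slow self-reaction of the alkyne.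

Step 11
Reactants: 18 2-{3,5-dibromo-2-[3,4,5-tribromo-2-(2,4-dibromophenoxy)phenoxy]phenyl}-4,4,5,5-tetramethyl-1,3,2-dioxaborolane
Product: 19 Bromoiesol A, 3,5-dibromo-2-[3,4,5-tribromo-2-(2,4-dibromophenoxy)phenoxy]phenol
Conditions: NaBO3·4H2O, THF/H2O, rt
Reagents that add atoms: sodium perborate [Na+].[O-]OB=O
Why: Oxidation of the aryl C–B bond by perborate (1,2-aryl shift from boron to oxygen in the peroxoborate, then hydrolysis) unveils the ring A hydroxyl at the carbon that carried boron and does not touch aryl bromides or diaryl ethers.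

**Compound list**

1 | 2,4-dibromo-1-iodobenzene | Brc1ccc(I)c(Br)c1 | starting material
2 | 2,4-dibromo-1-[hydroxy(tosyloxy)iodo]benzene | OI(OS(=O)(=O)c1ccc(C)cc1)c1ccc(Br)cc1Br | intermediate
3 | (2,4-dibromophenyl)(2,4,6-trimethoxyphenyl)iodonium tosylate | COc1cc(OC)c([I+]c2ccc(Br)cc2Br)c(OC)c1.Cc1ccc(S(=O)(=O)[O-])cc1 | intermediate
4 | 5-bromo-2-methoxyphenol | COc1ccc(Br)cc1O | starting material
5 | 2,3,4-tribromo-6-methoxyphenol | COc1cc(Br)c(Br)c(Br)c1O | intermediate
6 | 1,2,3-tribromo-4-(2,4-dibromophenoxy)-5-methoxybenzene | COc1cc(Br)c(Br)c(Br)c1Oc1ccc(Br)cc1Br | intermediate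
7 | 3,4,5-tribromo-2-(2,4-dibromophenoxy)phenol | Oc1cc(Br)c(Br)c(Br)c1Oc1ccc(Br)cc1Br | intermediate
8 | 1,2,3-tribromo-4-(2,4-dibromophenoxy)-5-(ethenyloxy)benzene | C=COc1cc(Br)c(Br)c(Br)c1Oc1ccc(Br)cc1Br | intermediate
9 | 1,2,3-tribromo-5-(1,2-dibromoethoxy)-4-(2,4-dibromophenoxy)benzene (racemic) | BrCC(Br)Oc1cc(Br)c(Br)c(Br)c1Oc1ccc(Br)cc1Br | intermediate
10 | 1,2,3-tribromo-5-{[(Z)-2-bromoethenyl]oxy}-4-(2,4-dibromophenoxy)benzene (Z isomer drawn, expected as the main isomer) | Br/C=C\Oc1cc(Br)c(Br)c(Br)c1Oc1ccc(Br)cc1Br | intermediate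
11 | 1,2,3-tribromo-4-(2,4-dibromophenoxy)-5-(ethynyloxy)benzene | C#COc1cc(Br)c(Br)c(Br)c1Oc1ccc(Br)cc1Br | intermediate
12 | lithium [3,4,5-tribromo-2-(2,4-dibromophenoxy)phenoxy]acetylide | [Li]C#COc1cc(Br)c(Br)c(Br)c1Oc1ccc(Br)cc1Br | intermediate
13 | lithium isopropoxy(pinacolato){[3,4,5-tribromo-2-(2,4-dibromophenoxy)phenoxy]ethynyl}borate | [Li+].CC(C)O[B-]1(C#COc2cc(Br)c(Br)c(Br)c2Oc2ccc(Br)cc2Br)OC(C)(C)C(C)(C)O1 | intermediate
14 | 2-{[3,4,5-tribromo-2-(2,4-dibromophenoxy)phenoxy]ethynyl}-4,4,5,5-tetramethyl-1,3,2-dioxaborolane | CC1(C)OB(C#COc2cc(Br)c(Br)c(Br)c2Oc2ccc(Br)cc2Br)OC1(C)C | intermediate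
15 | coumalic acid | O=C(O)c1ccc(=O)oc1 | starting material
16 | 3,5-dibromo-2H-pyran-2-one | O=c1occ(Br)cc1Br | intermediate
17 | 4,7-dibromo-6-(4,4,5,5-tetramethyl-1,3,2-dioxaborolan-2-yl)-5-[3,4,5-tribromo-2-(2,4-dibromophenoxy)phenoxy]-2-oxabicyclo[2.2.2]octa-5,7-dien-3-one (racemic) | O=C1OC2C(Br)=CC1(Br)C(Oc3cc(Br)c(Br)c(Br)c3Oc3ccc(Br)cc3Br)=C2B2OC(C)(C)C(C)(C)O2 | intermediate
18 | 2-{3,5-dibromo-2-[3,4,5-tribromo-2-(2,4-dibromophenoxy)phenoxy]phenyl}-4,4,5,5-tetramethyl-1,3,2-dioxaborolane | CC1(C)OB(c2cc(Br)cc(Br)c2Oc2cc(Br)c(Br)c(Br)c2Oc2ccc(Br)cc2Br)OC1(C)C | intermediate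
19 | Bromoiesol A, 3,5-dibromo-2-[3,4,5-tribromo-2-(2,4-dibromophenoxy)phenoxy]phenol | Oc1cc(Br)cc(Br)c1Oc1cc(Br)c(Br)c(Br)c1Oc1ccc(Br)cc1Br | target

**Step count**

Total steps: 11. Longest linear sequence: 9 steps (steps 2, 3, 4, 5, 6, 7, 8, 10, 11); steps 1 and 9 are side branches.

**Steps most likely to fail**

Step 10. The cycloaddition may be slower than thermal self-reaction of the ynol ether boronate. The C–B bond may be lost by protonolysis at 150 °C. The partners may also add in the opposite orientation, which would put boron next to the brominated carbon. Fallback, from 7 to 19: ring A is attached as a ready-made arene. Phenoxide 7 (K2CO3, DMF, 80 °C) should displace the fluoride of 1,5-dibromo-2-fluoro-3-nitrobenzene, the only leaving group activated by the ortho nitro group, to give 1,5-dibromo-3-nitro-2-[3,4,5-tribromo-2-(2,4-dibromophenoxy)phenoxy]benzene F1. Fe powder with NH4Cl in EtOH/H2O should reduce the nitro group without touching the aryl bromides and give the aniline F2. NaNO2 in H2SO4/AcOH at 0 °C should give the diazonium hydrogen sulfate F3, and heating in dilute aqueous H2SO4 should hydrolyse it to the phenol. Copper is left out of the hydrolysis to hold back Pschorr-type ring closure onto ring B. The fallback comes back to the route at 19.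

Step 7. Syn elimination from the minor E isomer may be incomplete, tert-butoxide may add across the new triple bond, and the terminal ynol ether may oligomerise on concentration. Fallback, from 7 to 11: the halovinyl ether is made stereodefined by addition instead of by bromination of a vinyl ether. Phenol 7 with KOtBu and an excess of (Z)-1,2-dichloroethene in THF/DMSO should give chloroacetylene in the flask by anti loss of HCl, and anti addition of the phenoxide should give the (Z)-2-chlorovinyl ether F4. H and Cl are anti in F4, so the non-nucleophilic KN(SiMe3)2 in THF at −78 °C, followed by an NH4Cl quench, should give 11, where the route is rejoined. This bypasses steps 5 and 6 as well.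

Step 8. The amide base may deprotonate the aryl C–H between two bromines, leading to halogen migration or aryne formation. The electron-rich triple bond may be protonated during the HCl quench, and the alkynyl C–B bond may hydrolyse on work-up. Fallback, from 11 to 14: base-free catalytic dehydrogenative borylation of the terminal alkyne with pinacolborane (HBpin, catalytic Fe(OTf)2, a divalent iron salt, and catalytic DABCO, toluene, 60–100 °C). No strong base, no borate and no acid quench are involved, the product is isolated by filtration and evaporation, and no new intermediate arises.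

Further compounds
F1 | step 10 | 1,5-dibromo-3-nitro-2-[3,4,5-tribromo-2-(2,4-dibromophenoxy)phenoxy]benzene | O=[N+]([O-])c1cc(Br)cc(Br)c1Oc1cc(Br)c(Br)c(Br)c1Oc1ccc(Br)cc1Br
F2 | step 10 | 3,5-dibromo-2-[3,4,5-tribromo-2-(2,4-dibromophenoxy)phenoxy]aniline | Nc1cc(Br)cc(Br)c1Oc1cc(Br)c(Br)c(Br)c1Oc1ccc(Br)cc1Br
F3 | step 10 | 3,5-dibromo-2-[3,4,5-tribromo-2-(2,4-dibromophenoxy)phenoxy]benzenediazonium hydrogen sulfate | N#[N+]c1cc(Br)cc(Br)c1Oc1cc(Br)c(Br)c(Br)c1Oc1ccc(Br)cc1Br.OS(=O)(=O)[O-]
F4 | step 7 | 1,2,3-tribromo-5-{[(Z)-2-chloroethenyl]oxy}-4-(2,4-dibromophenoxy)benzene | Cl/C=C\Oc1cc(Br)c(Br)c(Br)c1Oc1ccc(Br)cc1Br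
F0 | step 8 | none | none
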